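**Compound numbers used throughout:** 1 guaiacol, 2 trichloroethylene, 3 dichloroacetylene, 4 dichlorovinyl ether, 5 chlorotrimethylsilane, 6 chloroethynyl ether, 7 lithium acetylide, 8 silyl ynol ether, 9 3-hydroxy-2-pyrone, 10 3-methoxy-2-pyrone, 11 bridged lactone, 12 arylsilane, 13 dibromo arylsilane, 14 tribromo dimethyl ether, 15 tribromo diphenol, 16 target.

## The problem

Target 16 is an achiral, fully aromatic diaryl ether of two brominated catechol units, so there is no stereocentre to set and the whole task is one of position. Ring A carries its hydroxyl at C1, bromine at C2 and C4 and the ether oxygen at C6; ring B carries the ether oxygen at C1', its hydroxyl at C2' and bromine at C3', C5' and C6'. Four of the five bromines (C2, C4, C3', C5') lie ortho or para to a hydroxyl and can enter by ordinary phenol bromination. The fifth, at C6', is meta to the C2' hydroxyl and ortho to the ether oxygen, where no directing effect in ring B will put it. The same bromine leaves C1' flanked on both sides (C2'–O and C6'–Br), so joining the rings late through the C1'–O bond means substitution at a doubly ortho-blocked carbon. The free phenols are acidic and easily over-oxidised by halogen, and aryl C–Br bonds do not survive alkyllithiums, low-valent metals or hydrogenolysis; oxygen therefore travels as methyl ether and bromine enters only after the last organometallic step. The feature that opens a way in is the contiguous triad C6'(Br)–C1'(O)–C2'(O): C6' and C1' can be the two carbons of an alkyne bearing a silicon placeholder and the ring A aryloxy group, and C2'–C5' can be C3–C6 of a 3-oxygenated 2-pyrone whose lactone bridge leaves as carbon dioxide.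

## Retrosynthesis

**16 ⇒ 15.** The C2–Br and C3'–Br bonds are cut first. In diphenol 15 each ring already has its para position brominated and exactly one free position ortho to hydroxyl, so this bromination has only one place to go on each ring. Cutting the para bromines here as well would only move a selectivity question into the last step. The precursor has two bromines fewer. The forward reaction must stop at two equivalents of electrophilic bromine and leave the positions meta to hydroxyl alone.

**15 ⇒ 14.** The two O–H bonds are traced to O–CH3 in dimethyl ether 14. The methyl groups are kept this late for two reasons: they steer the preceding ring brominations para to themselves, and an earlier Lewis-acid ether cleavage would meet the aryl–silicon bond, which boron halides exchange. The skeleton is unchanged but the precursor has no acidic protons. The forward step must cleave both aryl methyl ethers without touching the diaryl ether or the C–Br bonds.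

**14 ⇒ 12.** Three C–Br bonds are cut: C6'–Br back to C6'–Si, and C4–Br and C5'–Br back to C–H para to the methoxy groups. Arylsilane 12 carries no halogen, so everything before it may use organolithium reagents and heat. Replacing silicon alone is not realistic, because the para positions of two anisole-type rings are at least as reactive as the ipso carbon; both of those positions are brominated in 16, so they are allowed to react. The forward sequence must substitute hydrogen without free acid (through 13), so that silicon is not lost by protonolysis before bromine replaces it.

**12 ⇒ 8 + 10.** Ring B is cut at C1'–C2' and C5'–C6', which opens it into silyl ynol ether 8 and 3-methoxy-2-pyrone 10 (with the lactone bridge restored in 11). Two neighbouring cuts were weighed against this one. Cutting C1'–O would require substitution at a carbon with two ortho substituents. Cutting C6'–Si by directed ortho-lithiation would offer competing sites beside each of the three oxygens. The cycloaddition instead fixes the 1,2,3-pattern in the act of making the ring and delivers it aromatic. The precursors are a six-membered heterocycle and an alkyne derived from guaiacol, with no substituted benzene ring B left to make. The forward reaction must place the aryloxy carbon next to the methoxy-bearing C3 of the pyrone and the silicon-bearing carbon on C6.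

**8 ⇒ 4 + 5 ⇒ 1 + 2.** The C(sp)–Si bond is cut to chlorotrimethylsilane 5 and lithium acetylide 7. The acetylide is traced through chloroalkyne 6 to dichlorovinyl ether 4, and the O–C(vinyl) bond of 4 is cut to guaiacol 1 and trichloroethylene 2 (through dichloroacetylene 3). This is the standard way to put an alkyne directly on a phenol oxygen; a copper-mediated O-alkynylation would be less secure. The forward steps must avoid attack of the organolithium on the methoxy-bearing ring.

**10 ⇒ 9.** The O–CH3 bond of the pyrone is cut to commercial 3-hydroxy-2-pyrone 9. The methyl group is needed because the acidic hydroxyl of 9 would add across the ynol ether, and it is the same protecting group as on ring A, so one operation removes both later.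

## Roads not taken

**Alternative 1:** Ring A is cut instead, at C5–C6 and C2–C3, back to an aryloxyacetone. The phenol 2-bromo-6-methoxyphenol A1 would be O-alkylated with a haloacetone to 1-(2-bromo-6-methoxyphenoxy)propan-2-one A2. Amine-catalysed Michael addition of A2 to acrolein A3 and intramolecular aldol condensation would close the carbocycle as racemic 6-(2-bromo-6-methoxyphenoxy)cyclohex-2-en-1-one A4. Enone A4 must still be dehydrogenated and brominated to the ring A phenol before ether cleavage and the ring B brominations.
- Merits: the awkward C6' bromine is bought in A1 with its position certain, the reagents are cheap, and nothing needs high temperature or an organolithium. In these respects it is better than the chosen plan.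
- Weak points: the annulation builds the easy ring (its pattern is that of guaiacol 1), so the ring-forming step solves no positional problem. The Michael step must go through the aryloxy-bearing α-carbon of A2 and not the methyl group, and competes with polymerisation of A3. Enone A4 is one unsaturation short of a phenol, and oxidative aromatisation passes through α-halo-α-aryloxy ketone stages from which aryloxide, that is all of ring B, can be expelled.
- Comparison: against the certainty of A1 the chosen plan sets a ring closure that delivers ring B already aromatic, with C6' marked by silicon, and no adjustment of oxidation level.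

**Alternative 2:** Here ring B is not built but dehydrogenated. The C–Br bonds at C3', C5' and C6' and the aromatic unsaturation are cut together, back to racemic 2-(3,5-dibromo-2-methoxyphenoxy)cyclohexan-1-one A5, an alkylation product of a dibrominated guaiacol-type phenol with a 2-halocyclohexanone. Excess electrophilic bromine in acetic acid would brominate and aromatise A5 in one operation to 3,4,6-tribromo-2-(3,5-dibromo-2-methoxyphenoxy)phenol A6, and phenol A6 is one ether cleavage short of 16.
- Merits: it is the shortest of the four plans and ring A arrives fully brominated in A5. The meta bromine has a mechanistic rationale: a 2-aryloxycyclohex-2-enone formed on the way is an enol ether whose β-carbon is the future C6'.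
- Weak points: that rationale holds only if bromination at this carbon precedes aromatisation. Once the ring is a phenol, C6' is meta to the hydroxyl and will not be brominated, and the under-brominated congener would be hard to separate from A6. Five oxidising equivalents also act on an α-aryloxy ketone, A5, that can lose aryloxide after α-halogenation.
- Comparison: on step count this road is clearly better. The chosen plan sets against it that the C6' substituent is fixed by the bond construction itself, and that each bromine then enters at a position with a single directing reason.

**Alternative 3:** The two hydroxyls are cut at C1–O and C2'–O and traced to formyl groups. The dialdehyde 2,4-dibromo-6-(2-bromo-6-formylphenoxy)benzaldehyde A7 would be assembled from two halobenzaldehydes by nucleophilic aromatic substitution, the formyl groups serving as activators. A double Baeyer–Villiger/Dakin sequence on A7 (peracid, then KOH in methanol) would give 2,4-dibromo-6-(2-bromo-6-hydroxyphenoxy)phenol A8. Bromination of A8 ortho and para to the ring B hydroxyl would finish.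
- Merits: three operations of long-established type; the C6' bromine and both ring A bromines are in place in A7 from the start, and the last step from A8 has no positional ambiguity.
- Weak points: both migrating aryl groups of A7 are electron-poor and the ring A formyl is flanked by bromine and aryloxy, so hydride migration to the carboxylic acid competes with aryl migration, and the step must succeed twice in one molecule to reach A8. The ether-forming substitution that makes A7 joins a hindered, weakly nucleophilic ortho-bromo-ortho-formyl phenoxide to a fluoride activated by a single formyl group.
- Comparison: in step count and in precedent for every operation this road is better than the chosen one. The chosen plan sets against it independence from aryl migratory aptitude, commodity starting materials (1, 2, 9), and an intermediate, 12, whose silicon can be exchanged for other groups, so that C6' congeners of 16 come from one late compound, which A8 does not offer.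

Key step: step 4

## Route

Remark: 4 is drawn as the E isomer expected from anti addition of the phenoxide to dichloroacetylene 3; its geometry is lost in step 2 and has no bearing on the route.

Step 1
Reactants: 1 guaiacol (2-methoxyphenol); 2 trichloroethylene
Product: 4 1-{[(E)-1,2-dichloroethenyl]oxy}-2-methoxybenzene, via dichloroacetylene 3 (not isolated)
Conditions: K2CO3, DMF, 70 °C
Reagents that add atoms: none
Why: Base eliminates HCl from 2 to give 3, to which the phenoxide adds in anti fashion; this is the standard preparation of aryl 1,2-dichlorovinyl ethers from phenols.

Step 2
Reactants: 4 1-{[(E)-1,2-dichloroethenyl]oxy}-2-methoxybenzene; 5 chlorotrimethylsilane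
Product: 8 [(2-methoxyphenoxy)ethynyl]trimethylsilane, via chloroethynyl ether 6 (not isolated), via lithium acetylide 7 (not isolated)
Conditions: n-BuLi (2.2 equiv), THF, −78 → −40 °C; then Me3SiCl, −78 °C → rt; NaHCO3 work-up
Reagents that add atoms: none
Why: Dehydrochlorination gives 6, chlorine–lithium exchange gives 7, and C-silylation gives 8; this is the established dichlorovinyl ether route to ynol ethers, run cold to keep butyllithium off the ring and worked up without acid because 8 hydrates easily.

Step 3
Reactants: 9 3-hydroxy-2H-pyran-2-one
Product: 10 3-methoxy-2H-pyran-2-one
Conditions: MeI, K2CO3, acetone, 40 °C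
Reagents that add atoms: iodomethane, CI
Why: Williamson O-methylation of the acidic enolic hydroxyl under mild carbonate conditions that leave the lactone intact; the methyl ether removes the proton that would otherwise add across the ynol ether in step 4.

Step 4
Reactants: 8 [(2-methoxyphenoxy)ethynyl]trimethylsilane; 10 3-methoxy-2H-pyran-2-one
Product: 12 [3-methoxy-2-(2-methoxyphenoxy)phenyl]trimethylsilane, via bridged lactone 11 (not isolated)
Conditions: 8 (1.5 equiv), BHT (cat.), mesitylene, sealed tube, 160–180 °C
Reagents that add atoms: none
Why: Proposed new method: pyrone 10 should act as the electron-poor diene across C3–C6 and ynol ether 8 as the electron-rich 2π partner in an intermolecular [4+2] cycloaddition that closes the new six-membered carbocycle as bridged lactone 11; retro-[4+2] loss of CO2 then gives the benzene ring directly, so no oxidation is needed. Bond formation is expected to be asynchronous: the silicon-bearing carbon of 8, the nucleophilic β-carbon of the ynol ether, attacks the electrophilic C6 of 10, and the oxygen-bearing carbon, whose developing positive charge is supported by the aryloxy lone pair and the β-silicon effect, closes onto C3. The closest known reaction types are the Alder–Rickert benzannulation of 2-pyrones with alkynes, including silyl-, boryl- and amino-substituted ones, and the inverse-demand addition of 2-pyrones to enol ethers and ketene acetals, in which the oxygen-bearing carbon likewise ends next to pyrone C3; an aryloxy(silyl)alkyne has not been shown in this role. The selectivity needed is regiochemical, silicon at C6' and aryloxy next to methoxy, and both the polarisation of the two partners and sterics (Me3Si going to the unsubstituted C6, away from the methoxy-bearing C3) point the same way. The two bridgehead stereocentres of 11 form as a racemate and vanish on aromatisation, so nothing has to be controlled there. No Lewis acid is used because 8 is acid-labile; its aryl group has no β-hydrogen, so the retro-ene route to a ketene that limits alkyl ynol ethers on heating is closed, and excess 8 with a radical inhibitor guards against thermal oligomerisation.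

Step 5
Reactants: 12 [3-methoxy-2-(2-methoxyphenoxy)phenyl]trimethylsilane
Product: 14 1,2-dibromo-3-(5-bromo-2-methoxyphenoxy)-4-methoxybenzene, via dibromo arylsilane 13 (not isolated)
Conditions: NBS (2.1 equiv), MeCN, 0 °C → rt; then Br2 (1.2 equiv), 0 °C → rt; aq. Na2S2O3
Reagents that add atoms: N-bromosuccinimide, O=C1CCC(=O)N1Br; bromine, BrBr
Why: NBS in MeCN brominates alkoxyarenes para to the alkoxy group (C4 and C5') without liberating HBr, which protects the C–Si bond from protonolysis; Br2 then replaces silicon by electrophilic ipso-substitution (bromodesilylation), the cationic intermediate being stabilised by the β-silicon effect.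

Step 6
Reactants: 14 1,2-dibromo-3-(5-bromo-2-methoxyphenoxy)-4-methoxybenzene
Product: 15 3,4-dibromo-2-(5-bromo-2-hydroxyphenoxy)phenol
Conditions: BBr3 (5 equiv), CH2Cl2, −78 °C → rt; then H2O
Reagents that add atoms: none
Why: Lewis-acid cleavage of aryl methyl ethers (boron coordination, bromide attack on methyl); the diaryl ether has no sp3 carbon to attack and the aryl bromides are inert, and the step is placed after silicon has gone because BBr3 would exchange it for boron.

Step 7
Reactants: 15 3,4-dibromo-2-(5-bromo-2-hydroxyphenoxy)phenol
Product: 16 3,4,6-tribromo-2-(3,5-dibromo-2-hydroxyphenoxy)phenol
Conditions: Br2 (2.1 equiv), AcOH, rt; aq. NaHSO3 work-up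
Reagents that add atoms: bromine, BrBr
Why: Electrophilic aromatic bromination directed by the free hydroxyls; on each ring the para position is occupied and only one ortho position (C2, C3') is open, while positions meta to hydroxyl are not attacked, and the reductive work-up returns any bromodienone to the phenol.

## Compound list

1 | guaiacol (2-methoxyphenol) | COc1ccccc1O | starting material
2 | trichloroethylene | ClC=C(Cl)Cl | starting material
3 | dichloroacetylene | ClC#CCl | intermediate (not isolated)
4 | 1-{[(E)-1,2-dichloroethenyl]oxy}-2-methoxybenzene | COc1ccccc1O/C(Cl)=C\Cl | intermediate
5 | chlorotrimethylsilane | C[Si](C)(C)Cl | starting material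
6 | 1-[(chloroethynyl)oxy]-2-methoxybenzene | COc1ccccc1OC#CCl | intermediate (not isolated)
7 | lithium (2-methoxyphenoxy)acetylide | COc1ccccc1OC#C[Li] | intermediate (not isolated)
8 | [(2-methoxyphenoxy)ethynyl]trimethylsilane | COc1ccccc1OC#C[Si](C)(C)C | intermediate
9 | 3-hydroxy-2H-pyran-2-one | O=C1OC=CC=C1O | starting material
10 | 3-methoxy-2H-pyran-2-one | COC1=CC=COC1=O | intermediate
11 | 4-methoxy-5-(2-methoxyphenoxy)-6-(trimethylsilyl)-2-oxabicyclo[2.2.2]octa-5,7-dien-3-one (racemic; bridgehead configurations tied by the bicycle) | COC12C=CC(OC1=O)C([Si](C)(C)C)=C2Oc1ccccc1OC | intermediate (not isolated)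
12 | [3-methoxy-2-(2-methoxyphenoxy)phenyl]trimethylsilane | COc1ccccc1Oc1c(OC)cccc1[Si](C)(C)C | intermediate
13 | [6-bromo-2-(5-bromo-2-methoxyphenoxy)-3-methoxyphenyl]trimethylsilane | COc1ccc(Br)cc1Oc1c(OC)ccc(Br)c1[Si](C)(C)C | intermediate (not isolated)
14 | 1,2-dibromo-3-(5-bromo-2-methoxyphenoxy)-4-methoxybenzene | COc1ccc(Br)cc1Oc1c(OC)ccc(Br)c1Br | intermediate
15 | 3,4-dibromo-2-(5-bromo-2-hydroxyphenoxy)phenol | Oc1ccc(Br)cc1Oc1c(O)ccc(Br)c1Br | intermediate
16 | 3,4,6-tribromo-2-(3,5-dibromo-2-hydroxyphenoxy)phenol | Oc1c(Br)cc(Br)cc1Oc1c(O)c(Br)cc(Br)c1Br | target

## Step count and least certain steps

Total: 7 steps. Longest linear sequence: 6 steps (steps 1, 2, 4, 5, 6, 7); step 3 is a one-step side branch.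

**Step 4 (key step, proposed new method).** The most likely failure is that no cycloaddition takes place below the temperature at which the ynol ether oligomerises or is hydrated by traces of acid: both partners are fairly electron-rich, and the methoxy group of 10 feeds electron density toward C6. A second possibility is leakage into the reversed orientation. The fallback gives up the ring construction and makes the C1'–O bond by nucleophilic aromatic substitution, all by known chemistry. It sets out from guaiacol 1. Compound 1 and purchased 2-fluoro-1-methoxy-3-nitrobenzene F1 (K2CO3, DMF, 90 °C) should give 1-methoxy-2-(2-methoxyphenoxy)-3-nitrobenzene F2, the ortho-nitro group activating the fluoride. Reduction (Fe, NH4Cl, aqueous EtOH, 80 °C) gives 3-methoxy-2-(2-methoxyphenoxy)aniline F3. Diazotisation (NaNO2, aqueous HBr, 0 °C) gives 3-methoxy-2-(2-methoxyphenoxy)benzenediazonium bromide F4, which CuBr in HBr converts by Sandmeyer reaction into 1-bromo-3-methoxy-2-(2-methoxyphenoxy)benzene F5; a high bromide concentration is used to outrun Pschorr-type closure onto ring A. NBS (2.1 equiv, MeCN) then brominates para to each methoxy group, and the sequence comes back to the route at 14.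

**Step 5.** The most likely failure is loss of silicon by protonolysis if acid builds up before the ipso step, or slow ipso attack at a carbon flanked by the new C5' bromine and the aryloxy group. A bromine entering ortho instead of para to the ring B methoxy would not be a failure, since such material converges on 16 in step 7. The fallback changes the way the C–Si bond becomes C–Br and sets out from 13, isolated after the NBS stage. BCl3 (CH2Cl2, 0 °C) exchanges silicon for boron to give dichloro[6-bromo-2-(5-bromo-2-methoxyphenoxy)-3-methoxyphenyl]borane F6. Pinacol converts this into 2-[6-bromo-2-(5-bromo-2-methoxyphenoxy)-3-methoxyphenyl]-4,4,5,5-tetramethyl-1,3,2-dioxaborolane F7. CuBr2 in aqueous MeOH at 80 °C then replaces boron by bromine (copper-mediated bromodeboronation, independent of ring electronics), returning to the route at 14.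

**Step 2.** The most likely failure is attack of butyllithium on the acetylenic carbon of 6 or 7 with expulsion of guaiacolate, or hydration of 8 during isolation. The fallback builds the triple bond by dehydrobromination with non-nucleophilic bases instead of chlorine–lithium exchange, and sets out from 1. Transfer vinylation (vinyl acetate, [Ir(cod)Cl]2, Na2CO3, toluene, 100 °C) gives 1-(ethenyloxy)-2-methoxybenzene F8. Br2 (CH2Cl2, −78 °C) gives the labile 1-(1,2-dibromoethoxy)-2-methoxybenzene F9, used crude. KOt-Bu (THF, −78 → 0 °C) removes HBr to give 1-{[(Z)-2-bromoethenyl]oxy}-2-methoxybenzene F10 (mainly Z expected; either isomer serves). LiN(i-Pr)2 (2.2 equiv, THF, −78 °C) eliminates again to 1-(ethynyloxy)-2-methoxybenzene F11 and deprotonates it in the same flask to lithium acetylide 7, which 5 silylates, so that the sequence rejoins the route at 8.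

## Further compounds

F1 | step 4 | 2-fluoro-1-methoxy-3-nitrobenzene | COc1cccc([N+](=O)[O-])c1F
F2 | step 4 | 1-methoxy-2-(2-methoxyphenoxy)-3-nitrobenzene | COc1ccccc1Oc1c(OC)cccc1[N+](=O)[O-]
F3 | step 4 | 3-methoxy-2-(2-methoxyphenoxy)aniline | COc1ccccc1Oc1c(OC)cccc1N
F4 | step 4 | 3-methoxy-2-(2-methoxyphenoxy)benzenediazonium bromide | COc1ccccc1Oc1c(OC)cccc1[N+]#N.[Br-]
F5 | step 4 | 1-bromo-3-methoxy-2-(2-methoxyphenoxy)benzene | COc1ccccc1Oc1c(OC)cccc1Br
F6 | step 5 | dichloro[6-bromo-2-(5-bromo-2-methoxyphenoxy)-3-methoxyphenyl]borane | COc1ccc(Br)cc1Oc1c(OC)ccc(Br)c1B(Cl)Cl
F7 | step 5 | 2-[6-bromo-2-(5-bromo-2-methoxyphenoxy)-3-methoxyphenyl]-4,4,5,5-tetramethyl-1,3,2-dioxaborolane | COc1ccc(Br)cc1Oc1c(OC)ccc(Br)c1B1OC(C)(C)C(C)(C)O1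
F8 | step 2 | 1-(ethenyloxy)-2-methoxybenzene | COc1ccccc1OC=C
F9 | step 2 | 1-(1,2-dibromoethoxy)-2-methoxybenzene (racemic) | COc1ccccc1OC(Br)CBr
F10 | step 2 | 1-{[(Z)-2-bromoethenyl]oxy}-2-methoxybenzene | COc1ccccc1O/C=C\Br
F11 | step 2 | 1-(ethynyloxy)-2-methoxybenzene | COc1ccccc1OC#C
A1 | alternative 1 | 2-bromo-6-methoxyphenol | COc1cccc(Br)c1O
A2 | alternative 1 | 1-(2-bromo-6-methoxyphenoxy)propan-2-one | CC(=O)COc1c(OC)cccc1Br
A3 | alternative 1 | acrolein (prop-2-enal) | C=CC=O
A4 | alternative 1 | 6-(2-bromo-6-methoxyphenoxy)cyclohex-2-en-1-one (racemic) | O=C1C=CCCC1Oc1c(OC)cccc1Br
A5 | alternative 2 | 2-(3,5-dibromo-2-methoxyphenoxy)cyclohexan-1-one (racemic) | COc1c(Br)cc(Br)cc1OC1CCCCC1=O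
A6 | alternative 2 | 3,4,6-tribromo-2-(3,5-dibromo-2-methoxyphenoxy)phenol | COc1c(Br)cc(Br)cc1Oc1c(O)c(Br)cc(Br)c1Br
A7 | alternative 3 | 2,4-dibromo-6-(2-bromo-6-formylphenoxy)benzaldehyde | O=Cc1c(Br)cc(Br)cc1Oc1c(C=O)cccc1Br
A8 | alternative 3 | 2,4-dibromo-6-(2-bromo-6-hydroxyphenoxy)phenol | Oc1c(Br)cc(Br)cc1Oc1c(O)cccc1Br
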